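In the first minutes the winter run races, reaching 24.3 % product by 2.00 min, and then it nearly stops: 45.7 % at 12.0 min, 47.0 % at 25.0 min. The noon run, at twice the charge, stops in the same way. I read this as a step that runs back, product forming with an unseen partner one for one. Where forward and back rates match, dividing one by the other removes time and leaves [product] squared over [starting material], a reaction quotient.

| flask | starting material | protic impurity | temperature | remark | time |
|---|---|---|---|---|---|
| winter | 0.018 M | 3.5 mM | −25 °C | run made earlier |  |
| summer | 0.070 M | 3.5 mM | 5 °C | run made earlier |  |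
| noon | 0.035 M | 5.2 mM | −25 °C | run made earlier |  |
| Sunday's | 0.035 M | 3.50 mM | −20 °C |  | 25 min |
| Wednesday's | 0.035 M | 3.50 mM | 5 °C |  | 25 min |
| Saturday's | 0.035 M | 3.50 mM | 30 °C |  | 25 min |

| run | time / min | product / % | starting material / % |
|---|---|---|---|
| winter | 2.00 | 24.3 | 68.0 |
| winter | 4.00 | 37.2 | 53.0 |
| winter | 8.00 | 44.3 | 44.6 |
| winter | 12.0 | 45.7 | 42.1 |
| winter | 25.0 | 47.0 | 38.6 |
| summer | 1.33 | 3.7 | 89.9 |
| summer | 3.00 | 5.6 | 87.5 |
| summer | 4.00 | 7.0 | 86.8 |
| summer | 6.00 | 7.0 | 84.5 |
| summer | 8.00 | 8.4 | 83.7 |
| noon | 2.00 | 23.3 | 66.2 |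
| noon | 6.00 | 36.6 | 48.5 |
| noon | 12.0 | 38.1 | 45.6 |
| noon | 20.0 | 36.4 | 42.9 |
| noon | 25.0 | 37.6 | 42.1 |

(each reading ± 0.5 percentage points)

- the flask with the highest amount of product, in percent of the starting material charged ("all alike" if they lie within 1.5 percentage points) (Sunday's / Wednesday's / Saturday's / all alike)
- final product, as a percentage of the starting material charged, in Sunday's
- final product, as a percentage of the starting material charged, in Wednesday's
- final product, as a percentage of the starting material charged, in Saturday's

- a reading or a percentage of product counts all its forms, free or not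
- a reading of starting material is of its free form alone

At the last readings this quotient is 0.0103 M in the winter run and 0.0118 M in the noon run, close despite the different charges. I keep their middle, 0.0110 M, as the stall quotient at −25 °C. The summer run gives 5.90 × 10⁻⁴ M at 5 °C, a fall by a factor of 18.6.

Assuming a fixed factor per degree, the quotient is 0.00676 M at −20 °C and 5.15 × 10⁻⁵ M at 30 °C. If the impurity takes its own charge of starting material, 0.0315 M remains, and product x then obeys x·x = q(pool − x). That gives 33.1 % for Sunday's, 11.5 % for Wednesday's and 3.57 % for Saturday's.

The weak link is that pool. The last two readings of the noon run leave 7.10 mM of its charge unaccounted, more than its impurity charge of 5.2 mM. Supposing that shortfall goes in step with the impurity charge, Sunday's pool is 0.0302 M, a guess that sets aside the two temperatures, −20 °C against −25 °C, and Sunday's comes to 32.3 %.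

The forecast says Sunday's, with 39 % (32 % to 46 %), 13 % (8 % to 20 %) and 4 % (1 % to 9 %), on the ground that “warming lowers the final yield”. It stands above my Sunday's figure.

Sunday's ends at 30.9 %, Wednesday's at 17.3 % and Saturday's at 12.7 %, so Sunday's holds most.

    starting material ⇌ product + released group (K = 0.00300 M, k = 0.00510 /s, Ea = 68.0 kJ/mol, ΔH = −88.0 kJ/mol)
    starting material + protic impurity → quenched substrate (k = 0.0540 /M/s, Ea = 46.0 kJ/mol)
    starting material + product ⇌ idle adduct, settled at all times (K = 23.0 /M, ΔH = −20.0 kJ/mol)
    released group → by-product carried off (k = 3.10 × 10⁻⁴ /s, Ea = 69.0 kJ/mol)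
    (constants at −20 °C)

Saturday's stands 9.1 percentage points above my figure, with 0.00442 M of by-product carried off and 2.05 × 10⁻⁵ M of released group left. Sunday's own end gives a quotient of 0.00645 M against my 0.00676 M. A flask like Sunday's kept at −35 °C ends with 48.9 % product and 32.2 % starting material, a quotient of 0.0261 M, where 0.0110 M carried down from −25 °C gives 0.0292 M.

The earlier runs and the new flask are calculated on assumed constants, noise included.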